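**Plan**

- Numbering (drimane type): ring A = C1, C2, C3, C4 (CMe2), C5, C10; ring B = C5, C6, C7, C8 (CHMe), C9 (C, Me, CH2 to the quinone), C10 (CH).
- Cuts: quinone C–N and C–OH (amine and hydroxide replace two OMe of a dimethoxyquinone made from a tetramethoxyarene); ring A at C2–C3 and C4–C5 (isobutylene + a ring B alkenyl triflate at C5 carrying a CH2CH2 radical precursor on C10); the C10 chain and C5 oxygen by alkylative 1,2-carbonyl transposition; C9–CH2Ar and C8–Me from 2-methylcyclohexenone.
- Forward: ring B first (conjugate methylation/benzylation), then the chain on C10 and the carbonyl moved to C5, then ring A closed onto ring B with isobutylene, then arene to quinone, amine last.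
- Enabling feature: in ring A the C3H2–C4Me2 segment is an isobutylene unit between a primary sp3 carbon (C2) and the vinylic carbon C5 of the ring B C5=C6 alkene, so ring A equals a 1,2-alkyl-alkenylation of isobutylene by a tethered radical precursor/alkenyl triflate pair; this fixes the alkene position and builds quaternary C4.
- Stereochemistry: C8 from ligand-controlled conjugate addition; C9 by enolate benzylation anti to the C8 methyl; C10 by hydroboration anti to the axial C9 methyl; the side-chain centre from (S)-2-methylbutylamine.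

Key step: step 10

Remark: compounds 1, 3, 9, 19 and 23 are taken as purchased.

**Route**

Step 1
Reactants: 1 1,2,4,5-tetramethoxybenzene
Product: 2 3-(bromomethyl)-1,2,4,5-tetramethoxybenzene
Conditions: (CH2O)n (1 equiv), HBr (33% in AcOH), AcOH, 20 °C; 1 in threefold excess
Reagents that add atoms: formaldehyde (as paraformaldehyde), C=O; hydrogen bromide, Br
Why: Bromomethylation (electrophilic aromatic substitution, then benzylic OH to Br) of the very electron-rich arene should stop at mono-substitution with excess 1, and the two free ring positions are equivalent.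

Step 2
Reactants: 3 2-methylcyclohex-2-en-1-one; 2 3-(bromomethyl)-1,2,4,5-tetramethoxybenzene
Product: 6 (2R,3S)-2,3-dimethyl-2-[(2,3,5,6-tetramethoxyphenyl)methyl]cyclohexan-1-one, via dimethylaluminium enolate 4 (not isolated), via lithium aluminate enolate 5 (not isolated)
Conditions: Me3Al, Cu(O2CC4H3S) (2 mol %), binaphthol-derived phosphoramidite ligand with a bis(1-arylethyl)amino group (4 mol %, the enantiomer that gives 3S), Et2O, −30 °C; then MeLi, THF/HMPA, 2, −30 °C to rt
Reagents that add atoms: trimethylaluminium, C[Al](C)C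
Why: Copper-catalysed asymmetric conjugate addition should set C8 (3S) under ligand control, and the regiodefined enolate, activated as its ate complex, should be benzylated anti to the new methyl, giving quaternary C9 with the two methyls cis (tandem conjugate addition–enolate alkylation).

Step 3
Reactants: 6 (2R,3S)-2,3-dimethyl-2-[(2,3,5,6-tetramethoxyphenyl)methyl]cyclohexan-1-one
Product: 8 (5S,6R)-5,6-dimethyl-6-[(2,3,5,6-tetramethoxyphenyl)methyl]cyclohex-1-en-1-yl trifluoromethanesulfonate, via potassium enolate 7 (not isolated)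
Conditions: KN(SiMe3)2, THF, −78 °C; PhNTf2, −78 to 0 °C
Reagents that add atoms: N-phenylbis(trifluoromethanesulfonimide), O=S(=O)(N(c1ccccc1)S(=O)(=O)C(F)(F)F)C(F)(F)F
Why: The ketone can enolise only toward the CH2 side (the other α-carbon is quaternary), so O-triflation of the enolate should give a single enol triflate.

Step 4
Reactants: 8 (5S,6R)-5,6-dimethyl-6-[(2,3,5,6-tetramethoxyphenyl)methyl]cyclohex-1-en-1-yl trifluoromethanesulfonate; 9 tert-butyl 3-bromopropanoate
Product: 11 tert-butyl 3-{(5S,6R)-5,6-dimethyl-6-[(2,3,5,6-tetramethoxyphenyl)methyl]cyclohex-1-en-1-yl}propanoate, via zinc homoenolate 10 (not isolated)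
Conditions: Zn dust (activated), LiCl, THF, 40 °C (9 to 10); then 8, Pd(PPh3)4 (5 mol %), THF/DMA, 60 °C
Reagents that add atoms: none
Why: Negishi C(sp2)–C(sp3) coupling of an enol triflate with an ester-stabilised zinc homoenolate should put the three-carbon ester chain on C10.

Step 5
Reactants: 11 tert-butyl 3-{(5S,6R)-5,6-dimethyl-6-[(2,3,5,6-tetramethoxyphenyl)methyl]cyclohex-1-en-1-yl}propanoate
Product: 13 tert-butyl 3-{(1S,2R,3S,6S)-6-hydroxy-2,3-dimethyl-2-[(2,3,5,6-tetramethoxyphenyl)methyl]cyclohexyl}propanoate, via alkylborane 12 (not isolated)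
Conditions: BH3·THF, THF, 0 °C to rt; then NaOH, H2O2, 0 °C
Reagents that add atoms: hydrogen peroxide, OO
Why: Hydroboration–oxidation should place boron on the less substituted C5 and hydrogen on C10 by syn addition to the face opposite the pseudoaxial C9 methyl, so the C10 hydrogen ends trans to that methyl and the chain trans to the arylmethyl group; the C5 carbinol centre is removed in step 6.

Step 6
Reactants: 13 tert-butyl 3-{(1S,2R,3S,6S)-6-hydroxy-2,3-dimethyl-2-[(2,3,5,6-tetramethoxyphenyl)methyl]cyclohexyl}propanoate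
Product: 14 tert-butyl 3-{(1S,2R,3S)-2,3-dimethyl-6-oxo-2-[(2,3,5,6-tetramethoxyphenyl)methyl]cyclohexyl}propanoate
Conditions: Dess–Martin periodinane, NaHCO3, CH2Cl2, 0 °C to rt
Reagents that add atoms: none
Why: Dess–Martin oxidation under buffered, non-basic conditions should give the ketone without epimerising the adjacent C10 centre.

Step 7
Reactants: 14 tert-butyl 3-{(1S,2R,3S)-2,3-dimethyl-6-oxo-2-[(2,3,5,6-tetramethoxyphenyl)methyl]cyclohexyl}propanoate
Product: 16 tert-butyl 3-{(1S,5S,6R)-5,6-dimethyl-6-[(2,3,5,6-tetramethoxyphenyl)methyl]-2-[(trifluoromethanesulfonyl)oxy]cyclohex-2-en-1-yl}propanoate, via potassium enolate 15 (not isolated)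
Conditions: KN(SiMe3)2, THF, −78 °C; PhNTf2, −78 to 0 °C
Reagents that add atoms: N-phenylbis(trifluoromethanesulfonimide), O=S(=O)(N(c1ccccc1)S(=O)(=O)C(F)(F)F)C(F)(F)F
Why: Kinetic deprotonation by the bulky amide should occur at the C6 methylene, not at the hindered C10 methine or the ester α-CH2, so O-triflation fixes the C5=C6 double bond and leaves C10 untouched.

Step 8
Reactants: 16 tert-butyl 3-{(1S,5S,6R)-5,6-dimethyl-6-[(2,3,5,6-tetramethoxyphenyl)methyl]-2-[(trifluoromethanesulfonyl)oxy]cyclohex-2-en-1-yl}propanoate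
Product: 17 3-{(1S,5S,6R)-5,6-dimethyl-6-[(2,3,5,6-tetramethoxyphenyl)methyl]-2-[(trifluoromethanesulfonyl)oxy]cyclohex-2-en-1-yl}propanoic acid
Conditions: CF3CO2H/CH2Cl2 (1:3), 0 °C to rt
Reagents that add atoms: none
Why: Acidolysis of the tert-butyl ester (loss of isobutylene) should leave the enol triflate and the aryl methyl ethers intact, and the only free arene position is flanked by two methoxy groups and should not be tert-butylated.

Step 9
Reactants: 17 3-{(1S,5S,6R)-5,6-dimethyl-6-[(2,3,5,6-tetramethoxyphenyl)methyl]-2-[(trifluoromethanesulfonyl)oxy]cyclohex-2-en-1-yl}propanoic acid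
Product: 18 1,3-dioxoisoindolin-2-yl 3-{(1S,5S,6R)-5,6-dimethyl-6-[(2,3,5,6-tetramethoxyphenyl)methyl]-2-[(trifluoromethanesulfonyl)oxy]cyclohex-2-en-1-yl}propanoate
Conditions: N-hydroxyphthalimide, N,N'-diisopropylcarbodiimide, DMAP (cat.), CH2Cl2, rt
Reagents that add atoms: N-hydroxyphthalimide, ON1C(=O)c2ccccc2C1=O
Why: Carbodiimide esterification should give the redox-active N-acyloxyphthalimide, a standard precursor of a primary alkyl radical by single-electron reduction.

Step 10
Reactants: 18 1,3-dioxoisoindolin-2-yl 3-{(1S,5S,6R)-5,6-dimethyl-6-[(2,3,5,6-tetramethoxyphenyl)methyl]-2-[(trifluoromethanesulfonyl)oxy]cyclohex-2-en-1-yl}propanoate; 19 2-methylpropene (isobutylene)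
Product: 20 (1R,2S,8aS)-1,2,5,5-tetramethyl-1-[(2,3,5,6-tetramethoxyphenyl)methyl]-1,2,3,5,6,7,8,8a-octahydronaphthalene
Conditions: NiBr2·MeOCH2CH2OMe (10 mol %), 4,4'-di-tert-butyl-2,2'-bipyridine (15 mol %), Zn dust (3 equiv), 19 (ca. 30 equiv, condensed in), DMA, sealed tube, 25 °C, slow addition of 18
Reagents that add atoms: none
Why: Proposed new method: zerovalent nickel should add oxidatively to the C5–OTf bond to give an alkenylnickel species (divalent nickel), while single-electron reduction of the N-acyloxyphthalimide by low-valent nickel or zinc releases CO2 and the primary C2 radical, which adds to the CH2 end of isobutylene (C2–C3) to give the tertiary C4 radical; this radical is captured by the tethered alkenylnickel centre, C(sp2)–C(sp3) reductive elimination from trivalent nickel forms C4–C5, and zinc returns nickel to the zerovalent state. The closest known reaction types are nickel-catalysed reductive three-component alkyl–aryl or alkyl–alkenyl difunctionalisation of alkenes and decarboxylative cross-electrophile coupling of redox-active esters with alkenyl electrophiles, including capture of tertiary radicals to make quaternary carbons; the new element is the tethering of both electrophiles so that an unactivated 1,1-disubstituted alkene is annulated. Ring A closes as a six-membered ring by reductive elimination from a seven-membered nickelacycle, a formal [4+2] union of the C2–C1–C10–C5 unit with the C3=C4 alkene. No stereocentre is created (C4 carries two methyls), and C8, C9 and C10 are untouched, C10 no longer being α to a carbonyl. The step needs the primary radical to add to isobutylene before it is trapped by nickel, reduced, or quenched by 1,5-hydrogen transfer from the benzylic CH2; direct trapping by the tethered alkenylnickel would have to close a strained cyclobutene through a five-membered nickelacycle and is expected to be reversible, and a large excess of isobutylene with slow radical generation favours addition. The C5=C6 position is fixed by the triflate, and only addition at the CH2 end of isobutylene gives a tertiary radical, which secures the regiochemistry.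

Step 11
Reactants: 20 (1R,2S,8aS)-1,2,5,5-tetramethyl-1-[(2,3,5,6-tetramethoxyphenyl)methyl]-1,2,3,5,6,7,8,8a-octahydronaphthalene
Product: 21 2,5-dimethoxy-3-{[(1R,2S,8aS)-1,2,5,5-tetramethyl-1,2,3,5,6,7,8,8a-octahydronaphthalen-1-yl]methyl}cyclohexa-2,5-diene-1,4-dione
Conditions: (NH4)2Ce(NO3)6 (2.5 equiv), MeCN/H2O 2:1, 0 °C
Reagents that add atoms: water, O
Why: Oxidative demethylation of a para-dimethoxy pair should give the 2,5-dimethoxy-1,4-benzoquinone (both para pairs of the symmetric arene give the same constitution), and the unactivated trisubstituted alkene should survive.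

Step 12
Reactants: 21 2,5-dimethoxy-3-{[(1R,2S,8aS)-1,2,5,5-tetramethyl-1,2,3,5,6,7,8,8a-octahydronaphthalen-1-yl]methyl}cyclohexa-2,5-diene-1,4-dione
Product: 22 2-hydroxy-5-methoxy-3-{[(1R,2S,8aS)-1,2,5,5-tetramethyl-1,2,3,5,6,7,8,8a-octahydronaphthalen-1-yl]methyl}cyclohexa-2,5-diene-1,4-dione
Conditions: KOH, MeOH/H2O, 0 °C to rt; then dilute HCl
Reagents that add atoms: potassium hydroxide, [K+].[OH-]
Why: Addition–elimination of hydroxide at a vinylogous ester; the methoxy flanked by the bulky CH2 substituent is twisted out of conjugation and should be the more electrophilic one, giving the 2-hydroxy-5-methoxy pattern, and the resulting vinylogous carboxylate should resist a second hydrolysis under these conditions.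

Step 13
Reactants: 22 2-hydroxy-5-methoxy-3-{[(1R,2S,8aS)-1,2,5,5-tetramethyl-1,2,3,5,6,7,8,8a-octahydronaphthalen-1-yl]methyl}cyclohexa-2,5-diene-1,4-dione; 23 (2S)-2-methylbutan-1-amine
Product: 24 nakijiquinone J, 2-hydroxy-5-{[(2S)-2-methylbutyl]amino}-3-{[(1R,2S,8aS)-1,2,5,5-tetramethyl-1,2,3,5,6,7,8,8a-octahydronaphthalen-1-yl]methyl}cyclohexa-2,5-diene-1,4-dione
Conditions: 23 (3 equiv), NaHCO3, EtOH, rt
Reagents that add atoms: none
Why: Conjugate addition–elimination of the primary amine at the only remaining vinylogous methyl ester (the hydroxy side is deactivated as its vinylogous carboxylate) should give the vinylogous amide; the amine stereocentre is not involved.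

**Compound list**

1 | 1,2,4,5-tetramethoxybenzene | COc1cc(OC)c(OC)cc1OC | starting material
2 | 3-(bromomethyl)-1,2,4,5-tetramethoxybenzene | BrCc1c(OC)c(OC)cc(OC)c1OC | intermediate
3 | 2-methylcyclohex-2-en-1-one | CC1=CCCCC1=O | starting material
4 | dimethylaluminium (3S)-2,3-dimethylcyclohex-1-en-1-olate | C[Al](C)OC1=C(C)[C@@H](C)CCC1 | intermediate (not isolated)
5 | lithium trimethyl[(3S)-2,3-dimethylcyclohex-1-en-1-olato]aluminate | [Li+].C[Al-](C)(C)OC1=C(C)[C@@H](C)CCC1 | intermediate (not isolated)
6 | (2R,3S)-2,3-dimethyl-2-[(2,3,5,6-tetramethoxyphenyl)methyl]cyclohexan-1-one | COc1cc(OC)c(OC)c(C[C@@]2(C)C(=O)CCC[C@@H]2C)c1OC | intermediate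
7 | potassium enolate of 6 | COc1cc(OC)c(OC)c(C[C@@]2(C)C([O-])=CCC[C@@H]2C)c1OC.[K+] | intermediate (not isolated)
8 | (5S,6R)-5,6-dimethyl-6-[(2,3,5,6-tetramethoxyphenyl)methyl]cyclohex-1-en-1-yl trifluoromethanesulfonate | COc1cc(OC)c(OC)c(C[C@@]2(C)C(OS(=O)(=O)C(F)(F)F)=CCC[C@@H]2C)c1OC | intermediate
9 | tert-butyl 3-bromopropanoate | CC(C)(C)OC(=O)CCBr | starting material
10 | tert-butyl 3-(bromozincio)propanoate | CC(C)(C)OC(=O)CC[Zn]Br | intermediate (not isolated)
11 | tert-butyl 3-{(5S,6R)-5,6-dimethyl-6-[(2,3,5,6-tetramethoxyphenyl)methyl]cyclohex-1-en-1-yl}propanoate | COc1cc(OC)c(OC)c(C[C@@]2(C)C(CCC(=O)OC(C)(C)C)=CCC[C@@H]2C)c1OC | intermediate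
12 | alkylborane from 11 (BH2 on C5, cis to the C10 hydrogen) | COc1cc(OC)c(OC)c(C[C@@]2(C)[C@H](CCC(=O)OC(C)(C)C)[C@@H](B)CC[C@@H]2C)c1OC | intermediate (not isolated)
13 | tert-butyl 3-{(1S,2R,3S,6S)-6-hydroxy-2,3-dimethyl-2-[(2,3,5,6-tetramethoxyphenyl)methyl]cyclohexyl}propanoate | COc1cc(OC)c(OC)c(C[C@@]2(C)[C@H](CCC(=O)OC(C)(C)C)[C@@H](O)CC[C@@H]2C)c1OC | intermediate
14 | tert-butyl 3-{(1S,2R,3S)-2,3-dimethyl-6-oxo-2-[(2,3,5,6-tetramethoxyphenyl)methyl]cyclohexyl}propanoate | COc1cc(OC)c(OC)c(C[C@@]2(C)[C@H](CCC(=O)OC(C)(C)C)C(=O)CC[C@@H]2C)c1OC | intermediate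
15 | potassium enolate of 14 (C5=C6) | COc1cc(OC)c(OC)c(C[C@@]2(C)[C@H](CCC(=O)OC(C)(C)C)C([O-])=CC[C@@H]2C)c1OC.[K+] | intermediate (not isolated)
16 | tert-butyl 3-{(1S,5S,6R)-5,6-dimethyl-6-[(2,3,5,6-tetramethoxyphenyl)methyl]-2-[(trifluoromethanesulfonyl)oxy]cyclohex-2-en-1-yl}propanoate | COc1cc(OC)c(OC)c(C[C@@]2(C)[C@H](CCC(=O)OC(C)(C)C)C(OS(=O)(=O)C(F)(F)F)=CC[C@@H]2C)c1OC | intermediate
17 | 3-{(1S,5S,6R)-5,6-dimethyl-6-[(2,3,5,6-tetramethoxyphenyl)methyl]-2-[(trifluoromethanesulfonyl)oxy]cyclohex-2-en-1-yl}propanoic acid | COc1cc(OC)c(OC)c(C[C@@]2(C)[C@H](CCC(=O)O)C(OS(=O)(=O)C(F)(F)F)=CC[C@@H]2C)c1OC | intermediate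
18 | 1,3-dioxoisoindolin-2-yl ester of 17 | COc1cc(OC)c(OC)c(C[C@@]2(C)[C@H](CCC(=O)ON3C(=O)c4ccccc4C3=O)C(OS(=O)(=O)C(F)(F)F)=CC[C@@H]2C)c1OC | intermediate
19 | 2-methylpropene (isobutylene) | CC(C)=C | starting material
20 | (1R,2S,8aS)-1,2,5,5-tetramethyl-1-[(2,3,5,6-tetramethoxyphenyl)methyl]-1,2,3,5,6,7,8,8a-octahydronaphthalene | COc1cc(OC)c(OC)c(C[C@@]2(C)[C@@H]3CCCC(C)(C)C3=CC[C@@H]2C)c1OC | intermediate
21 | 2,5-dimethoxy-3-{[(1R,2S,8aS)-1,2,5,5-tetramethyl-1,2,3,5,6,7,8,8a-octahydronaphthalen-1-yl]methyl}cyclohexa-2,5-diene-1,4-dione | COC1=CC(=O)C(OC)=C(C[C@@]2(C)[C@@H]3CCCC(C)(C)C3=CC[C@@H]2C)C1=O | intermediate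
22 | 2-hydroxy-5-methoxy-3-{[(1R,2S,8aS)-1,2,5,5-tetramethyl-1,2,3,5,6,7,8,8a-octahydronaphthalen-1-yl]methyl}cyclohexa-2,5-diene-1,4-dione | COC1=CC(=O)C(O)=C(C[C@@]2(C)[C@@H]3CCCC(C)(C)C3=CC[C@@H]2C)C1=O | intermediate
23 | (2S)-2-methylbutan-1-amine | CC[C@H](C)CN | starting material
24 | nakijiquinone J | CC[C@H](C)CNC1=CC(=O)C(O)=C(C[C@@]2(C)[C@@H]3CCCC(C)(C)C3=CC[C@@H]2C)C1=O | target

**Count and risks**

Total steps: 13. Longest linear sequence: 13 steps (1 → 2 → 6 → … → 24; the route is linear because the benzyl bromide enters at step 2).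

Most likely to fail:

Step 10 (proposed new method). The primary radical may be captured by nickel, reduced, or lost by 1,5-hydrogen transfer before it adds to isobutylene, and reductive elimination at the hindered quaternary carbon may be slow. The fallback sets out from 18 and returns at 20, using known reactions in two stages. Visible-light decarboxylative radical allylation of 18 with (2-methylallyl) phenyl sulfone (Ru(bpy)3(PF6)2, Hantzsch ester, i-Pr2NEt, CH2Cl2, blue light) should give (4S,5R,6S)-4,5-dimethyl-6-(4-methylpent-4-en-1-yl)-5-[(2,3,5,6-tetramethoxyphenyl)methyl]cyclohex-1-en-1-yl trifluoromethanesulfonate F1; the sulfone traps the radical much faster than isobutylene does. An intramolecular reductive Heck reaction (Pd(OAc)2, PPh3, HCO2Na, Et4NCl, DMF, 80 °C) should then close ring A by 6-exo-trig carbopalladation of the 1,1-disubstituted alkene, and the neopentyl alkylpalladium, which has no β-hydrogen, should be reduced by formate to the second methyl group, giving 20.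

Step 5. Borane may add with poor or reversed facial selectivity, so C10 is formed with the wrong configuration (and could also epimerise at the ketone stage). The fallback sets out from 11 and returns at 14. If reagents prefer the face syn to the C9 methyl, 11 would be epoxidised from that face (3-chloroperbenzoic acid, NaHCO3, CH2Cl2) to the epoxide of 11 with the oxirane oxygen cis to the C9 methyl F2. A Meinwald rearrangement (LiClO4, toluene, 80 °C) would open the epoxide at the tertiary C10 and shift hydride from C5 to C10 anti to the departing oxygen; this puts the C10 hydrogen on the face opposite to that reached by syn-hydroboration from the same side and gives ketone 14 directly.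

Step 12. Hydroxide may attack the wrong methoxy-bearing carbon, or both, so the hydroxy and methoxy groups end up exchanged. The fallback sets out from 21 and returns at 24. Both vinylogous esters of 21 would be hydrolysed (NaOH, aqueous dioxane, then acid) to 2,5-dihydroxy-3-{[(1R,2S,8aS)-1,2,5,5-tetramethyl-1,2,3,5,6,7,8,8a-octahydronaphthalen-1-yl]methyl}cyclohexa-2,5-diene-1,4-dione F3, which would be condensed with amine 23 (EtOH, 60 °C). The hydroxy group next to the ring CH, not the one shielded by the bulky CH2 substituent, should be exchanged for the amine, giving 24.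

**Further compounds**

F1 | step 10 | (4S,5R,6S)-4,5-dimethyl-6-(4-methylpent-4-en-1-yl)-5-[(2,3,5,6-tetramethoxyphenyl)methyl]cyclohex-1-en-1-yl trifluoromethanesulfonate | COc1cc(OC)c(OC)c(C[C@@]2(C)[C@H](CCCC(C)=C)C(OS(=O)(=O)C(F)(F)F)=CC[C@@H]2C)c1OC
F2 | step 5 | tert-butyl 3-{2,3-dimethyl-2-[(2,3,5,6-tetramethoxyphenyl)methyl]-7-oxabicyclo[4.1.0]heptan-1-yl}propanoate, oxirane oxygen cis to the C9 methyl | COc1cc(OC)c(OC)c(C[C@@]2(C)[C@]3(CCC(=O)OC(C)(C)C)O[C@@H]3CC[C@@H]2C)c1OC
F3 | step 12 | 2,5-dihydroxy-3-{[(1R,2S,8aS)-1,2,5,5-tetramethyl-1,2,3,5,6,7,8,8a-octahydronaphthalen-1-yl]methyl}cyclohexa-2,5-diene-1,4-dione | OC1=CC(=O)C(O)=C(C[C@@]2(C)[C@@H]3CCCC(C)(C)C3=CC[C@@H]2C)C1=O
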